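All runs were computed with made-up constants; noise was put on by code.

- Picture a one-step world: J + X gives Z, and the bench rule of thumb says to charge one equivalent of X and expect 100% of the J charged as Z.

| setting | dawn | noon | flask |
|---|---|---|---|
| J | 0.055 M | 0.055 M | 0.055 M |
| X | 0.17 M | 0.17 M | 0.170 M |
| G | 0.0165 M | 0.0083 M | 0.0165 M |
| remark | the very flask that is asked about, followed so far | run made earlier |  |
| time |  |  | 3.0 d |

| run | time / h | Z / % | L / % | J / % |
|---|---|---|---|---|
| dawn | 5.00 | 44 | 5 | 0 |
| dawn | 10.0 | 28 | 4 | 1 |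
| dawn | 15.0 | 15 | 4 | 1 |
| dawn | 20.0 | 8 | 1 | 0 |
| dawn | 25.0 | 4 | 0 | 0 |
| dawn | 30.0 | 3 | 2 | 1 |
| noon | 4.00 | 56 | 7 | 1 |
| noon | 6.00 | 45 | 9 | 1 |
| noon | 12.0 | 24 | 3 | 0 |
| noon | 20.0 | 16 | 0 | 4 |
| noon | 30.0 | 9 | 2 | 1 |
| noon | 48.0 | 2 | 0 | 0 |

(readings scatter by 1.5 percentage points)

- equivalents of X to J, everything else as given, that leave most Z at 3.0 d
- the amount of Z then, in percent of the J charged
- the amount of Z with the amounts as given



- Read the Z trace from first to last reading: Z falls at about 0.107 h⁻¹ in the dawn run and about 0.0757 h⁻¹ in the noon run. The dawn run is faster with twice the G, so you should count G as a consumer of Z.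
- The rule of thumb stops working where that consumer's charge is not small against J. Call the G share, g, the charge of G as a fraction of the charge of J; in this flask it is 30.0%.
- My own reckoning assumes that one G takes one Z. At one equivalent of X or more, once G has reacted to the end, the ceiling on Z is one minus g, or 70.0%.
- The forecast puts the best charge at 1.05 equiv, with Z there at 82%, and Z as charged at 0.1%. Its ground: “The best charge is therefore about one equivalent, which exhausts X on J, the much faster partner.” Its best Z stands above my ceiling.

    X + L → Q + E (k = 13.0 M⁻¹ h⁻¹)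
    J + X → Z + E (k = 9.30 M⁻¹ h⁻¹)
    Z + G → D (k = 3.80 M⁻¹ h⁻¹)
    X + Z → L + E (k = 1.50 M⁻¹ h⁻¹)

- The flask gives its best Z, 43.7%, at 1.20 equiv, and 0.349% as charged; that best Z stands below the ceiling by 26 percentage points. The neighbour flask holds 0.043 M of X, a fraction 0.782 of the J charged, which is short of one equivalent. Its ceiling is therefore that fraction minus g, or 48.2%. At 3.00 d in that neighbour, D is 29.9%, G is down to 0.445% of its own charge, and X, the limiting reagent there, is at 0%. Z stands at 33.1%, below its ceiling, beside 30.8% of unreacted J.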